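## Retrosynthetic overview

1. Feature: ring A is a beta-resorcylate, with the ester carbonyl on C1, hydroxyls on C2 and C4 and the C11 side chain on C6, and it is esterified by a hindered secondary carbinol. Oxygen on every second carbon is the imprint of a 3,5,7-trioxo ester folded by a C1–C6 aldol condensation.
2. Key disconnection: the ring A C1–C6 bond and the ester C–O bond are cut together. This leads to a diketo-dioxinone (masked acylketene, chain hydroxyl silylated) and the ring B alcohol (phenols benzylated). The ester forms first and ring A second, so no 2,6-disubstituted benzoic acid has to be esterified.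
3. Diketo-dioxinone: terminal C-acylation of the dianion of 6-(2-oxopropyl)dioxinone by a C12 Weinreb amide. The amide comes from (R)-1,2-epoxypentane and hept-6-enyl Grignard, then silylation, hydroboration and oxidation.
4. Alcohol half: (R)-1,2-epoxypentane and hex-5-enyl Grignard give the C11 chain, which is joined to 1,3-bis(benzyloxy)-5-bromobenzene by B-alkyl Suzuki coupling.
5. Ring order: ring B is bought and ring A is the only ring formed (step 11). Both R centres come from the same epoxide, and desilylation and hydrogenolysis end the route.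

Key step: step 11

Assumption: (R)-1,2-epoxypentane is taken as a purchasable single enantiomer. CIP analysis of the given SMILES gives R at both carbinol centres.

Remark on chain length:
- The acid half needs twelve carbons (carbonyl carbon, seven CH2, carbinol, propyl), hence epoxide C5 plus a C7 Grignard.
- In the alcohol half the aryl group is attached to the terminal alkene carbon without loss of carbon. Eleven carbons are therefore needed, hence epoxide C5 plus a C6 Grignard. A C7 Grignard would leave eight CH2 groups between carbinol and ring B.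

Polycarbonyl compounds are drawn as keto tautomers.

## Route

Step 1
Reactants: 1 7-bromohept-1-ene; 2 (R)-1,2-epoxypentane
Product: 4 (R)-dodec-11-en-4-ol, via hept-6-enylmagnesium bromide 3 (not isolated)
Conditions: Mg, I2 (cat.), THF, rt → 45 °C; then CuI (10 mol%), 2, THF, −30 → 0 °C
Reagents that add atoms: none
Why: Cu-catalysed Grignard opening of a terminal epoxide is an SN2 attack at the unsubstituted CH2, so the C–O bond at the stereocentre is never touched and the R configuration of 2 is carried unchanged into C4 of 4.

Step 2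
Reactants: 4 (R)-dodec-11-en-4-ol
Product: 5 (R)-tert-butyl(dodec-11-en-4-yloxy)dimethylsilane
Conditions: TBSCl, imidazole, DMF, rt
Reagents that add atoms: tert-butyldimethylsilyl chloride, CC(C)(C)[Si](C)(C)Cl
Why: Imidazole-promoted silylation of a secondary alcohol masks the only hydroxyl of this half, which has to stay silent when the ketene is generated in step 11.

Step 3
Reactants: 5 (R)-tert-butyl(dodec-11-en-4-yloxy)dimethylsilane
Product: 7 (R)-9-(tert-butyldimethylsilyloxy)dodecan-1-ol, via B-alkyl-9-BBN adduct 6 (not isolated)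
Conditions: 9-BBN, THF, 0 °C → rt; then NaOH (3 M aq), H2O2 (30% aq), 0 °C → rt
Reagents that add atoms: hydrogen peroxide, OO
Why: Hydroboration–oxidation with the bulky 9-BBN places boron and then oxygen on the terminal carbon only, and the secondary silyl ether tolerates the short alkaline peroxide treatment.

Step 4
Reactants: 7 (R)-9-(tert-butyldimethylsilyloxy)dodecan-1-ol
Product: 9 (R)-9-(tert-butyldimethylsilyloxy)dodecanoic acid, via aldehyde 8 (not isolated)
Conditions: TEMPO (20 mol%), PhI(OAc)2, MeCN/H2O 1:1, rt
Reagents that add atoms: water, O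
Why: Oxoammonium (TEMPO) oxidation in aqueous MeCN takes the primary alcohol through aldehyde 8 and its hydrate to the acid under nearly neutral conditions that spare the silyl ether and cannot reach the remote stereocentre.

Step 5
Reactants: 9 (R)-9-(tert-butyldimethylsilyloxy)dodecanoic acid
Product: 11 (R)-9-(tert-butyldimethylsilyloxy)-N-methoxy-N-methyldodecanamide, via acyl imidazole 10 (not isolated)
Conditions: CDI, CH2Cl2, rt; then MeNH(OMe)·HCl, rt
Reagents that add atoms: N,O-dimethylhydroxylamine hydrochloride, CNOC.Cl
Why: CDI activation and aminolysis give the Weinreb amide, preferred to imidazolide 10 as acyl donor because it can be isolated free of N–H imidazole (a proton source for a dianion) and because its chelated tetrahedral adduct holds until the quench.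

Step 6
Reactants: 12 2,2,6-trimethyl-4H-1,3-dioxin-4-one
Product: 14 2,2-dimethyl-6-(2-oxopropyl)-4H-1,3-dioxin-4-one, via lithium dienolate 13 (not isolated)
Conditions: 12 (2 equiv), LiN(SiMe3)2, THF, −78 °C; AcCl (1 equiv), −78 °C; 1 M HCl
Reagents that add atoms: acetyl chloride, CC(=O)Cl
Why: The lithium dienolate of the dioxinone is acylated by acid chlorides at its gamma (exocyclic CH2) carbon in a vinylogous Claisen condensation, and the second equivalent of 13 absorbs the acidic proton of the product.

Step 7
Reactants: 14 2,2-dimethyl-6-(2-oxopropyl)-4H-1,3-dioxin-4-one; 11 (R)-9-(tert-butyldimethylsilyloxy)-N-methoxy-N-methyldodecanamide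
Product: 16 6-[(R)-12-(tert-butyldimethylsilyloxy)-2,4-dioxopentadecyl]-2,2-dimethyl-4H-1,3-dioxin-4-one, via dilithium dianion 15 (not isolated)
Conditions: 14 (2 equiv), LiN(iPr)2 (4.2 equiv), THF, −78 → −40 °C; 11 (1 equiv), −78 → −20 °C; AcOH, −78 °C
Reagents that add atoms: none
Why: Double deprotonation gives a dianion whose last-formed terminal carbanion is its most nucleophilic site (gamma-functionalisation of 1,3-dicarbonyl dianions), so Claisen-type acylation by the Weinreb amide extends the chain at the former methyl carbon and the 1,3-diketone is released only at the acidic quench.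

Step 8
Reactants: 17 6-bromohex-1-ene; 2 (R)-1,2-epoxypentane
Product: 19 (R)-undec-10-en-4-ol, via hex-5-enylmagnesium bromide 18 (not isolated)
Conditions: Mg, I2 (cat.), THF, rt; then CuI (10 mol%), 2, THF, −30 → 0 °C
Reagents that add atoms: none
Why: The same Cu-catalysed SN2 epoxide opening as in step 1 keeps the R centre, and any cyclopentylmethyl Grignard arising from radical cyclisation during Mg insertion leads to an alkene-free alcohol that is inert in step 10 and separable there.

Step 9
Reactants: 20 5-bromoresorcinol
Product: 21 1,3-bis(benzyloxy)-5-bromobenzene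
Conditions: BnBr, K2CO3, acetone, reflux
Reagents that add atoms: benzyl bromide, BrCc1ccccc1
Why: Williamson etherification of both phenols installs hydrogenolysable ethers and removes every acidic O–H of ring B before the ketene step.

Step 10
Reactants: 19 (R)-undec-10-en-4-ol; 21 1,3-bis(benzyloxy)-5-bromobenzene
Product: 23 (R)-11-[3,5-bis(benzyloxy)phenyl]undecan-4-ol, via B-alkyl-9-BBN adduct 22 (not isolated)
Conditions: 9-BBN (2.2 equiv), THF, 0 °C → rt; then 21, Pd(dppf)Cl2 (5 mol%), K3PO4 (3 M aq), DMF, 60 °C
Reagents that add atoms: none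
Why: In this B-alkyl Suzuki–Miyaura coupling 9-BBN adds anti-Markovnikov to the terminal alkene, the extra equivalent covers any borinate formation at the free carbinol (undone by the aqueous base), and the base-activated borane hands its primary alkyl group to the arylpalladium bromide, with dppf favouring reductive elimination over beta-hydride elimination.

Step 11
Reactants: 16 6-[(R)-12-(tert-butyldimethylsilyloxy)-2,4-dioxopentadecyl]-2,2-dimethyl-4H-1,3-dioxin-4-one; 23 (R)-11-[3,5-bis(benzyloxy)phenyl]undecan-4-ol
Product: 27 (R)-11-[3,5-bis(benzyloxy)phenyl]undecan-4-yl 6-[(R)-8-(tert-butyldimethylsilyloxy)undecyl]-2,4-dihydroxybenzoate, via acylketene 24 (not isolated), via triketo ester 25 (not isolated), via cyclic aldol 26 (not isolated)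
Conditions: 16 (1.2 equiv), 23, PhMe, 110 °C; then Cs2CO3, MeOH, rt; then AcOH, rt
Reagents that add atoms: none
Why: At 110 °C the dioxinone ring of 16 fragments in a [4+2] cycloreversion into acetone and acylketene 24, and the carbinol oxygen of 23 adds to the sterically open ketene carbon without acid, base or coupling reagent, so the ester C–O bond is in place while the future ring A is still an open chain and no ortho substituent shields the carbonyl. The closest known reaction type is this same sequence, dioxinone thermolysis with alcohol capture followed by base-then-acid aromatisation, which is established for beta-resorcylate esters and resorcylic acid lactones of secondary alcohols. Cs2CO3 then converts 25 into its enolates, and in ring A numbering the carbon between the ester carbonyl and the C2 ketone (C1) bonds to the carbonyl carbon of the terminal C6 ketone, a 6-(enolendo)-exo-trig closure to 26, after which elimination of water and tautomerisation of the C2 and C4 ketones, brought to completion by AcOH, deliver the benzenoid ring. No lasting stereocentre is created (the two sp3 ring centres of 26 vanish on aromatisation), and both R carbinol centres are spectators because neither of their C–O bonds is broken. Chemoselective capture needs a single free O–H, secured by the silyl ether of 16 and the benzyl ethers of 23 (a free chain hydroxyl would close a 16-membered triketo lactone on its own ketene), and the regioselectivity needed is aldol closure (C1 to C6) over Claisen closure (C5 onto the ester carbonyl with loss of 23), secured because under a mild carbonate base the ketone is a better electrophile than the hindered secondary ester. AcOH is used instead of a mineral acid so that the secondary silyl ether is kept.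

Step 12
Reactants: 27 (R)-11-[3,5-bis(benzyloxy)phenyl]undecan-4-yl 6-[(R)-8-(tert-butyldimethylsilyloxy)undecyl]-2,4-dihydroxybenzoate
Product: 28 (R)-11-[3,5-bis(benzyloxy)phenyl]undecan-4-yl 2,4-dihydroxy-6-[(R)-8-hydroxyundecyl]benzoate
Conditions: HF·pyridine, THF, 0 °C → rt
Reagents that add atoms: none
Why: Fluoride-driven cleavage of the Si–O bond under mildly acidic conditions leaves the doubly ortho-substituted ester, the phenols and the benzyl ethers untouched and does not involve the C–O bond of the stereocentre.

Step 13
Reactants: 28 (R)-11-[3,5-bis(benzyloxy)phenyl]undecan-4-yl 2,4-dihydroxy-6-[(R)-8-hydroxyundecyl]benzoate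
Product: 29 integracin B, (R)-11-(3,5-dihydroxyphenyl)undecan-4-yl 2,4-dihydroxy-6-[(R)-8-hydroxyundecyl]benzoate
Conditions: H2 (1 atm), 10% Pd/C, EtOAc/EtOH, rt
Reagents that add atoms: none
Why: Catalytic hydrogenolysis cleaves only the two benzylic C–O bonds of the ring B ethers, because the ester oxygen sits on a non-benzylic secondary carbon, and should give the target with both R centres intact.

## Compound list

1 | 7-bromohept-1-ene | C=CCCCCCBr | starting material
2 | (R)-1,2-epoxypentane | CCC[C@@H]1CO1 | starting material
3 | hept-6-enylmagnesium bromide (formed in the flask) | C=CCCCCC[Mg]Br | intermediate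
4 | (R)-dodec-11-en-4-ol | CCC[C@@H](O)CCCCCCC=C | intermediate
5 | (R)-tert-butyl(dodec-11-en-4-yloxy)dimethylsilane | CCC[C@@H](O[Si](C)(C)C(C)(C)C)CCCCCCC=C | intermediate
6 | 9-[(R)-9-(tert-butyldimethylsilyloxy)dodecyl]-9-borabicyclo[3.3.1]nonane (formed in the flask) | CCC[C@@H](O[Si](C)(C)C(C)(C)C)CCCCCCCCB1C2CCCC1CCC2 | intermediate
7 | (R)-9-(tert-butyldimethylsilyloxy)dodecan-1-ol | CCC[C@@H](O[Si](C)(C)C(C)(C)C)CCCCCCCCO | intermediate
8 | (R)-9-(tert-butyldimethylsilyloxy)dodecanal (formed in the flask) | CCC[C@@H](O[Si](C)(C)C(C)(C)C)CCCCCCCC=O | intermediate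
9 | (R)-9-(tert-butyldimethylsilyloxy)dodecanoic acid | CCC[C@@H](O[Si](C)(C)C(C)(C)C)CCCCCCCC(=O)O | intermediate
10 | (R)-9-(tert-butyldimethylsilyloxy)-1-(imidazol-1-yl)dodecan-1-one (formed in the flask) | CCC[C@@H](O[Si](C)(C)C(C)(C)C)CCCCCCCC(=O)n1ccnc1 | intermediate
11 | (R)-9-(tert-butyldimethylsilyloxy)-N-methoxy-N-methyldodecanamide | CCC[C@@H](O[Si](C)(C)C(C)(C)C)CCCCCCCC(=O)N(C)OC | intermediate
12 | 2,2,6-trimethyl-4H-1,3-dioxin-4-one | CC1=CC(=O)OC(C)(C)O1 | starting material
13 | lithium 2,2-dimethyl-6-methylidene-1,3-dioxin-4-olate (formed in the flask) | [Li+].C=C1C=C([O-])OC(C)(C)O1 | intermediate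
14 | 2,2-dimethyl-6-(2-oxopropyl)-4H-1,3-dioxin-4-one | CC(=O)CC1=CC(=O)OC(C)(C)O1 | intermediate
15 | dilithium dianion of 14, deprotonated at the CH2 and at the CH3 (formed in the flask) | [Li+].[Li+].C=C([O-])C=C1C=C([O-])OC(C)(C)O1 | intermediate
16 | 6-[(R)-12-(tert-butyldimethylsilyloxy)-2,4-dioxopentadecyl]-2,2-dimethyl-4H-1,3-dioxin-4-one | CCC[C@@H](O[Si](C)(C)C(C)(C)C)CCCCCCCC(=O)CC(=O)CC1=CC(=O)OC(C)(C)O1 | intermediate
17 | 6-bromohex-1-ene | C=CCCCCBr | starting material
18 | hex-5-enylmagnesium bromide (formed in the flask) | C=CCCCC[Mg]Br | intermediate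
19 | (R)-undec-10-en-4-ol | CCC[C@@H](O)CCCCCC=C | intermediate
20 | 5-bromoresorcinol | Oc1cc(O)cc(Br)c1 | starting material
21 | 1,3-bis(benzyloxy)-5-bromobenzene | Brc1cc(OCc2ccccc2)cc(OCc2ccccc2)c1 | intermediate
22 | (R)-11-(9-borabicyclo[3.3.1]nonan-9-yl)undecan-4-ol (formed in the flask) | CCC[C@@H](O)CCCCCCCB1C2CCCC1CCC2 | intermediate
23 | (R)-11-[3,5-bis(benzyloxy)phenyl]undecan-4-ol | CCC[C@@H](O)CCCCCCCc1cc(OCc2ccccc2)cc(OCc2ccccc2)c1 | intermediate
24 | acylketene, (R)-15-(tert-butyldimethylsilyloxy)-3,5,7-trioxooctadec-1-en-1-one (formed in the flask) | CCC[C@@H](O[Si](C)(C)C(C)(C)C)CCCCCCCC(=O)CC(=O)CC(=O)C=C=O | intermediate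
25 | (R)-11-[3,5-bis(benzyloxy)phenyl]undecan-4-yl (R)-15-(tert-butyldimethylsilyloxy)-3,5,7-trioxooctadecanoate (formed in the flask) | CCC[C@@H](O[Si](C)(C)C(C)(C)C)CCCCCCCC(=O)CC(=O)CC(=O)CC(=O)O[C@H](CCC)CCCCCCCc1cc(OCc2ccccc2)cc(OCc2ccccc2)c1 | intermediate
26 | (R)-11-[3,5-bis(benzyloxy)phenyl]undecan-4-yl 2-[(R)-8-(tert-butyldimethylsilyloxy)undecyl]-2-hydroxy-4,6-dioxocyclohexane-1-carboxylate, undefined at the two ring sp3 centres (formed in the flask) | CCC[C@@H](O[Si](C)(C)C(C)(C)C)CCCCCCCC1(O)CC(=O)CC(=O)C1C(=O)O[C@H](CCC)CCCCCCCc1cc(OCc2ccccc2)cc(OCc2ccccc2)c1 | intermediate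
27 | (R)-11-[3,5-bis(benzyloxy)phenyl]undecan-4-yl 6-[(R)-8-(tert-butyldimethylsilyloxy)undecyl]-2,4-dihydroxybenzoate | CCC[C@@H](O[Si](C)(C)C(C)(C)C)CCCCCCCc1cc(O)cc(O)c1C(=O)O[C@H](CCC)CCCCCCCc1cc(OCc2ccccc2)cc(OCc2ccccc2)c1 | intermediate
28 | (R)-11-[3,5-bis(benzyloxy)phenyl]undecan-4-yl 2,4-dihydroxy-6-[(R)-8-hydroxyundecyl]benzoate | CCC[C@@H](O)CCCCCCCc1cc(O)cc(O)c1C(=O)O[C@H](CCC)CCCCCCCc1cc(OCc2ccccc2)cc(OCc2ccccc2)c1 | intermediate
29 | integracin B | CCC[C@@H](O)CCCCCCCc1cc(O)cc(O)c1C(=O)O[C@H](CCC)CCCCCCCc1cc(O)cc(O)c1 | target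

## Step count and risks

Total step count: 13.
Longest linear sequence: 9 steps (1, 2, 3, 4, 5, 7, 11, 12, 13).

**1. Step 11 (key step).**
- Risk: capture of the ketene by the hindered secondary carbinol may be outrun by attack of an enol oxygen of the same chain on the ketene, or by ketene dimerisation.
- Risk: in the base phase, Claisen-type closure with expulsion of the alcohol may compete.
- Loss of the silyl group in the acid phase would be harmless, because it only anticipates step 12.
- Fallback (ring A first, ester second, by transesterification of a benzodioxinone): it sets out from 16 and 23. Et3N in CH2Cl2 at rt should aromatise 16 with the dioxinone still in place to the benzodioxinone F1. BnBr and K2CO3 in acetone cap its free phenol to give the benzyl ether F2. Alcohol 23 is converted with NaH in THF at 0 °C into the sodium alkoxide F3, which opens the carbonyl of F2 with loss of acetone (rt → 50 °C) to the ester F4. HF·pyridine then gives the carbinol F5, and H2 over 10% Pd/C removes all three benzyl ethers. The fallback comes back to the route at 29.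

**2. Step 7.**
- Risk: incomplete second deprotonation.
- Risk: proton exchange between the dianion and the alpha-CH2 of the amide.
- Risk: base- or silica-induced self-aromatisation of the product during isolation, which would erode the acylation.
- Fallback (aldol addition and oxidation instead of acylation): it sets out from 7 and 14. Dess–Martin periodinane in CH2Cl2 oxidises 7 to aldehyde 8, which is now isolated. Dianion 15, made as in step 7, adds to 8 at −78 °C through its terminal carbon to give the hydroxy keto-dioxinone F6 as a mixture of carbinol epimers. A second Dess–Martin oxidation erases that centre, and the fallback comes back to the route at 16. Steps 4 and 5 then fall away.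

**3. Step 10.**
- Risk: consumption of the borane by the free carbinol.
- Risk: protodeboronation or beta-hydride elimination of the alkylpalladium species.
- Risk: sluggish oxidative addition into the electron-rich aryl bromide, which may hold back the coupling.
- Fallback (olefin cross-metathesis and diimide reduction): it sets out from 19 and 21. Coupling of 21 with CH2=CHBF3K (Pd(dppf)Cl2, Cs2CO3, THF/H2O, 70 °C) gives the styrene F7. Cross-metathesis of F7 (in excess) with 19 (second-generation Grubbs catalyst, CH2Cl2, 40 °C) gives the alkenol F8. In this step the terminal CH2 of 19 leaves as ethylene and is replaced by the styrene CH, so the chain stays at eleven carbons. Diimide (TsNHNH2, NaOAc, DME/H2O, reflux) saturates the alkene without touching the benzyl ethers, and the fallback comes back to the route at 23.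

## Further compounds

F1 | step 11 | 5-[(R)-8-(tert-butyldimethylsilyloxy)undecyl]-7-hydroxy-2,2-dimethyl-4H-benzo[d][1,3]dioxin-4-one | CCC[C@@H](O[Si](C)(C)C(C)(C)C)CCCCCCCc1cc(O)cc2OC(C)(C)OC(=O)c12
F2 | step 11 | 7-(benzyloxy)-5-[(R)-8-(tert-butyldimethylsilyloxy)undecyl]-2,2-dimethyl-4H-benzo[d][1,3]dioxin-4-one | CCC[C@@H](O[Si](C)(C)C(C)(C)C)CCCCCCCc1cc(OCc3ccccc3)cc2OC(C)(C)OC(=O)c12
F3 | step 11 | sodium (R)-11-[3,5-bis(benzyloxy)phenyl]undecan-4-olate | [Na+].CCC[C@@H]([O-])CCCCCCCc1cc(OCc2ccccc2)cc(OCc2ccccc2)c1
F4 | step 11 | (R)-11-[3,5-bis(benzyloxy)phenyl]undecan-4-yl 4-(benzyloxy)-6-[(R)-8-(tert-butyldimethylsilyloxy)undecyl]-2-hydroxybenzoate | CCC[C@@H](O[Si](C)(C)C(C)(C)C)CCCCCCCc1cc(OCc2ccccc2)cc(O)c1C(=O)O[C@H](CCC)CCCCCCCc1cc(OCc2ccccc2)cc(OCc2ccccc2)c1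
F5 | step 11 | (R)-11-[3,5-bis(benzyloxy)phenyl]undecan-4-yl 4-(benzyloxy)-2-hydroxy-6-[(R)-8-hydroxyundecyl]benzoate | CCC[C@@H](O)CCCCCCCc1cc(OCc2ccccc2)cc(O)c1C(=O)O[C@H](CCC)CCCCCCCc1cc(OCc2ccccc2)cc(OCc2ccccc2)c1
F6 | step 7 | 6-[(12R)-12-(tert-butyldimethylsilyloxy)-4-hydroxy-2-oxopentadecyl]-2,2-dimethyl-4H-1,3-dioxin-4-one (both C4 epimers) | CCC[C@@H](O[Si](C)(C)C(C)(C)C)CCCCCCCC(O)CC(=O)CC1=CC(=O)OC(C)(C)O1
F7 | step 10 | 1,3-bis(benzyloxy)-5-vinylbenzene | C=Cc1cc(OCc2ccccc2)cc(OCc2ccccc2)c1
F8 | step 10 | (R,E)-11-[3,5-bis(benzyloxy)phenyl]undec-10-en-4-ol | CCC[C@@H](O)CCCCC/C=C/c1cc(OCc2ccccc2)cc(OCc2ccccc2)c1
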